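**Retrosynthetic overview**
1. The ten-membered ring is opened at the C1=C10 (Z) olefin: ring-closing metathesis of a dienol is the last step, so the carbocycle is formed last.
2. The γ-lactone (C6–C7 and C6–O bonds) is formed first, by a chiral-phosphoric-acid-catalysed allylboration/lactonisation that joins a C1–C6 enal to a C7–C13 allylboronate; the C11 methyl then comes from conjugate reduction.
3. The enal: organocatalytic allylboration of an achiral C5 aldehyde sets C3; the ester comes from (R)-2-methylbutanoic acid, made by asymmetric hydrogenation of tiglic acid.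
4. The allylboronate: organocatalytic acetaldehyde aldol on methacrolein sets C9; Morita–Baylis–Hillman reaction, acetylation and allylic borylation complete it.
5. Germacrane numbering is used for positions: C3 ester, C4=C5 (E), C6 lactone O, C7 ring fusion, C9 OH, C10=C1 (Z), C11 α-methyl carbon, C12 lactone C=O.

Assumption: the configuration is read directly from the SMILES, i.e. (3S,6R,7S,9S,11R), 1(10)Z,4E, a cis-fused lactone with the C11 methyl cis to C8, and an (R)-2-methylbutanoate.

**Route**

Step 1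
Reactants: 1 (2E)-3-methyl-4-oxobut-2-en-1-yl acetate; 2 allylboronic acid pinacol ester
Product: 3 (2E,4S)-4-hydroxy-3-methylhepta-2,6-dien-1-yl acetate
Conditions: (S)-TRIP (5 mol %), 4 Å MS, PhMe, −30 °C
Reagents that add atoms: none
Why: Chiral-phosphoric-acid-catalysed allylboration through a closed chair in which the acid hydrogen-bonds a pinacol oxygen and the formyl C–H; (S)-TRIP sends the allyl group to the Si face of the enal and sets the 4S centre (C3 of the target), the sense being that known for aryl and α,β-unsaturated aldehydes (to be confirmed by Mosher analysis).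

Step 2
Reactants: 4 tiglic acid
Product: 5 (2R)-2-methylbutanoic acid
Conditions: Ru(OAc)2[(R)-H8-BINAP] (0.5 mol %), H2 (1.5 atm), MeOH, 20 °C
Reagents that add atoms: none
Why: Noyori-type asymmetric hydrogenation of an α,β-unsaturated acid bound as its carboxylate; the (R)-ligand gives the (R)-acid in high ee.

Step 3
Reactants: 3 (2E,4S)-4-hydroxy-3-methylhepta-2,6-dien-1-yl acetate; 5 (2R)-2-methylbutanoic acid
Product: 6 (2E,4S)-3-methyl-4-{[(2R)-2-methylbutanoyl]oxy}hepta-2,6-dien-1-yl acetate
Conditions: DCC, DMAP (cat.), CH2Cl2, 0 °C to rt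
Reagents that add atoms: none
Why: Steglich esterification of the secondary allylic alcohol; no stereocentre is touched and an α-alkyl acid does not racemise under these conditions.

Step 4
Reactants: 6 (2E,4S)-3-methyl-4-{[(2R)-2-methylbutanoyl]oxy}hepta-2,6-dien-1-yl acetate
Product: 7 (4S,5E)-7-hydroxy-5-methylhepta-1,5-dien-4-yl (2R)-2-methylbutanoate
Conditions: K2CO3 (0.1 equiv), MeOH, 0 °C
Reagents that add atoms: none
Why: Chemoselective base-catalysed methanolysis (transesterification): the primary acetate is cleaved much faster than the hindered secondary α-branched ester, and the E olefin rules out acyl migration.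

Step 5
Reactants: 7 (4S,5E)-7-hydroxy-5-methylhepta-1,5-dien-4-yl (2R)-2-methylbutanoate
Product: 8 (4S,5E)-5-methyl-7-oxohepta-1,5-dien-4-yl (2R)-2-methylbutanoate
Conditions: TEMPO (10 mol %), PhI(OAc)2, CH2Cl2, rt
Reagents that add atoms: none
Why: Oxoammonium (TEMPO) oxidation of the primary allylic alcohol to the E-enal without touching the olefins or the ester.

Step 6
Reactants: 9 methacrolein; 10 tert-butyl(dimethyl)(vinyloxy)silane
Product: 11 (3S)-3-{[tert-butyl(dimethyl)silyl]oxy}-4-methylpent-4-enal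
Conditions: IDPi Brønsted acid (1 mol %; antipode giving 3S), PhMe, −60 °C
Reagents that add atoms: none
Why: Organocatalytic Mukaiyama-type single aldolisation of an acetaldehyde enol silane: the confined chiral imidodiphosphorimidate anion pairs with the silylated aldehyde, one face is attacked to set the 3S centre (C9 of the target), and silyl transfer gives the protected aldol so that it does not react again.

Step 7
Reactants: 11 (3S)-3-{[tert-butyl(dimethyl)silyl]oxy}-4-methylpent-4-enal; 12 methyl acrylate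
Product: 13 methyl (5S)-5-{[tert-butyl(dimethyl)silyl]oxy}-3-hydroxy-6-methyl-2-methylidenehept-6-enoate (mixture of C3 epimers)
Conditions: DABCO (0.5 equiv), MeOH (2 equiv), neat 12, rt, 4 d
Reagents that add atoms: none
Why: Morita–Baylis–Hillman reaction; the new carbinol centre forms unselectively and is erased in step 9, while the silyl ether and the isopropenyl group are inert.

Step 8
Reactants: 13 methyl (5S)-5-{[tert-butyl(dimethyl)silyl]oxy}-3-hydroxy-6-methyl-2-methylidenehept-6-enoate
Product: 14 methyl (5S)-3-acetoxy-5-{[tert-butyl(dimethyl)silyl]oxy}-6-methyl-2-methylidenehept-6-enoate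
Conditions: Ac2O, pyridine, DMAP (cat.), CH2Cl2, 0 °C
Reagents that add atoms: acetic anhydride, CC(=O)OC(C)=O
Why: Simple acylation that turns the allylic hydroxyl into a leaving group for the allylic substitution.

Step 9
Reactants: 14 methyl (5S)-3-acetoxy-5-{[tert-butyl(dimethyl)silyl]oxy}-6-methyl-2-methylidenehept-6-enoate
Product: 15 methyl (2E,5S)-5-{[tert-butyl(dimethyl)silyl]oxy}-6-methyl-2-[(4,4,5,5-tetramethyl-1,3,2-dioxaborolan-2-yl)methyl]hepta-2,6-dienoate
Conditions: B2pin2, CuCl (10 mol %), LiCl, KOAc, DMF, rt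
Reagents that add atoms: bis(pinacolato)diboron, CC1(C)OB(OC1(C)C)B1OC(C)(C)C(C)(C)O1
Why: Copper-catalysed SN2′ (allylic) borylation of a Morita–Baylis–Hillman acetate: boryl-copper adds to the acrylate terminus and acetate is expelled, giving the trisubstituted olefin with the chain trans to the ester (cis to CH2B), the geometry needed for a syn-selective allylboration.

Step 10
Reactants: 8 (4S,5E)-5-methyl-7-oxohepta-1,5-dien-4-yl (2R)-2-methylbutanoate; 15 methyl (2E,5S)-5-{[tert-butyl(dimethyl)silyl]oxy}-6-methyl-2-[(4,4,5,5-tetramethyl-1,3,2-dioxaborolan-2-yl)methyl]hepta-2,6-dienoate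
Product: 17 (1E,3S)-1-[(2S,3S)-3-{(2S)-2-{[tert-butyl(dimethyl)silyl]oxy}-3-methylbut-3-en-1-yl}-4-methylidene-5-oxooxolan-2-yl]-2-methylhexa-1,5-dien-3-yl (2R)-2-methylbutanoate, via syn-homoallylic pinacol borate 16 (not isolated)
Conditions: (R)-TRIP (10 mol %), 4 Å MS, PhMe, 0 °C to rt; then 45 °C
Reagents that add atoms: none
Why: Proposed new method: a chiral phosphoric acid is used to drive and steer the allylboration of an ester-deactivated, γ-branched 2-(methoxycarbonyl)allyl pinacol boronate with a β,β-disubstituted enal as a fragment coupling, a pairing not yet shown in this catalysis; the P–OH hydrogen-bonds the pseudo-axial pinacol oxygen and so raises the Lewis acidity of boron (the effect achiral Brønsted acids are known to have on these sluggish boronates) while P=O holds the formyl C–H, so the aldehyde reacts on its Re face in a closed chair (Zimmerman–Traxler-type) transition state, the γ-chain cis to CH2B sits axial and gives the syn adduct 16 (C6 and C7 set together under catalyst control), and the borate oxygen then attacks the neighbouring ester to close the cis-γ-lactone with loss of MeO–Bpin; the closest known reactions are the chiral-phosphoric-acid-catalysed allyl- and crotylboration of aldehydes with simple pinacol boronates and the achiral acid-catalysed 2-alkoxycarbonylallylboration–lactonisation.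

Step 11
Reactants: 17 (1E,3S)-1-[(2S,3S)-3-{(2S)-2-{[tert-butyl(dimethyl)silyl]oxy}-3-methylbut-3-en-1-yl}-4-methylidene-5-oxooxolan-2-yl]-2-methylhexa-1,5-dien-3-yl (2R)-2-methylbutanoate
Product: 18 (1E,3S)-1-[(2R,3S,4R)-3-{(2S)-2-{[tert-butyl(dimethyl)silyl]oxy}-3-methylbut-3-en-1-yl}-4-methyl-5-oxooxolan-2-yl]-2-methylhexa-1,5-dien-3-yl (2R)-2-methylbutanoate
Conditions: NaBH4, MeOH/THF, −20 °C; AcOH quench
Reagents that add atoms: none
Why: 1,4-Hydride (conjugate) reduction of the α-methylene lactone; methanol protonates the enolate on the face opposite the two cis substituents at C6 and C7, so the new methyl ends up cis to both (C11 = R, the all-cis lactone), and the isolated olefins, esters and silyl ether are untouched.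

Step 12
Reactants: 18 (1E,3S)-1-[(2R,3S,4R)-3-{(2S)-2-{[tert-butyl(dimethyl)silyl]oxy}-3-methylbut-3-en-1-yl}-4-methyl-5-oxooxolan-2-yl]-2-methylhexa-1,5-dien-3-yl (2R)-2-methylbutanoate
Product: 19 (1E,3S)-1-[(2R,3S,4R)-3-[(2S)-2-hydroxy-3-methylbut-3-en-1-yl]-4-methyl-5-oxooxolan-2-yl]-2-methylhexa-1,5-dien-3-yl (2R)-2-methylbutanoate
Conditions: HF·pyridine, THF/pyridine, 0 °C to rt
Reagents that add atoms: none
Why: Fluoride desilylation under mildly acidic conditions frees the C9 hydroxyl without epimerising the base-sensitive C11 centre or cleaving the esters.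

Step 13
Reactants: 19 (1E,3S)-1-[(2R,3S,4R)-3-[(2S)-2-hydroxy-3-methylbut-3-en-1-yl]-4-methyl-5-oxooxolan-2-yl]-2-methylhexa-1,5-dien-3-yl (2R)-2-methylbutanoate
Product: 20 (3R,3aS,5S,6Z,9S,10E,11aR)-5-hydroxy-3,6,10-trimethyl-2-oxo-2,3,3a,4,5,8,9,11a-octahydrocyclodeca[b]furan-9-yl (2R)-2-methylbutanoate
Conditions: second-generation Hoveyda–Grubbs catalyst RuCl2(SIMes)(=CH-C6H4-2-OiPr) (15 mol %), 1,4-benzoquinone (30 mol %), PhMe (0.5 mM), 80 °C
Reagents that add atoms: none
Why: Ring-closing metathesis between the vinyl group (C1) and the isopropenyl group (C10): the cis-fused lactone holds both arms on one face, the free allylic hydroxyl helps the catalyst load onto the hindered olefin, and the ten-membered ring, which already holds one E olefin, is expected to close to the cis (Z) trisubstituted olefin; no stereocentre is touched.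

**Compound list**
1 | (2E)-3-methyl-4-oxobut-2-en-1-yl acetate | CC(=O)OC/C=C(\C)C=O | starting material
2 | allylboronic acid pinacol ester | C=CCB1OC(C)(C)C(C)(C)O1 | starting material
3 | (2E,4S)-4-hydroxy-3-methylhepta-2,6-dien-1-yl acetate | C=CC[C@H](O)/C(C)=C/COC(C)=O | intermediate
4 | tiglic acid, (2E)-2-methylbut-2-enoic acid | C/C=C(\C)C(=O)O | starting material
5 | (2R)-2-methylbutanoic acid | CC[C@@H](C)C(=O)O | intermediate
6 | (2E,4S)-3-methyl-4-{[(2R)-2-methylbutanoyl]oxy}hepta-2,6-dien-1-yl acetate | C=CC[C@H](OC(=O)[C@H](C)CC)/C(C)=C/COC(C)=O | intermediate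
7 | (4S,5E)-7-hydroxy-5-methylhepta-1,5-dien-4-yl (2R)-2-methylbutanoate | C=CC[C@H](OC(=O)[C@H](C)CC)/C(C)=C/CO | intermediate
8 | (4S,5E)-5-methyl-7-oxohepta-1,5-dien-4-yl (2R)-2-methylbutanoate | C=CC[C@H](OC(=O)[C@H](C)CC)/C(C)=C/C=O | intermediate
9 | methacrolein | CC(=C)C=O | starting material
10 | tert-butyl(dimethyl)(vinyloxy)silane | C=CO[Si](C)(C)C(C)(C)C | starting material
11 | (3S)-3-{[tert-butyl(dimethyl)silyl]oxy}-4-methylpent-4-enal | O=CC[C@H](O[Si](C)(C)C(C)(C)C)C(C)=C | intermediate
12 | methyl acrylate | C=CC(=O)OC | starting material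
13 | methyl (5S)-5-{[tert-butyl(dimethyl)silyl]oxy}-3-hydroxy-6-methyl-2-methylidenehept-6-enoate (C3 epimers) | COC(=O)C(=C)C(O)C[C@H](O[Si](C)(C)C(C)(C)C)C(C)=C | intermediate
14 | methyl (5S)-3-acetoxy-5-{[tert-butyl(dimethyl)silyl]oxy}-6-methyl-2-methylidenehept-6-enoate (C3 epimers) | COC(=O)C(=C)C(OC(C)=O)C[C@H](O[Si](C)(C)C(C)(C)C)C(C)=C | intermediate
15 | methyl (2E,5S)-5-{[tert-butyl(dimethyl)silyl]oxy}-6-methyl-2-[(4,4,5,5-tetramethyl-1,3,2-dioxaborolan-2-yl)methyl]hepta-2,6-dienoate | COC(=O)/C(CB1OC(C)(C)C(C)(C)O1)=C/C[C@H](O[Si](C)(C)C(C)(C)C)C(C)=C | intermediate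
16 | methyl (3S,4S,5E,7S)-3-[(2S)-2-{[tert-butyl(dimethyl)silyl]oxy}-3-methylbut-3-en-1-yl]-6-methyl-2-methylidene-7-{[(2R)-2-methylbutanoyl]oxy}-4-[(4,4,5,5-tetramethyl-1,3,2-dioxaborolan-2-yl)oxy]deca-5,9-dienoate | CC[C@@H](C)C(=O)O[C@@H](CC=C)/C(C)=C/[C@H](OB1OC(C)(C)C(C)(C)O1)[C@@H](C[C@H](O[Si](C)(C)C(C)(C)C)C(C)=C)C(=C)C(=O)OC | intermediate (not isolated)
17 | (1E,3S)-1-[(2S,3S)-3-{(2S)-2-{[tert-butyl(dimethyl)silyl]oxy}-3-methylbut-3-en-1-yl}-4-methylidene-5-oxooxolan-2-yl]-2-methylhexa-1,5-dien-3-yl (2R)-2-methylbutanoate | CC[C@@H](C)C(=O)O[C@@H](CC=C)/C(C)=C/[C@@H]1OC(=O)C(=C)[C@@H]1C[C@H](O[Si](C)(C)C(C)(C)C)C(C)=C | intermediate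
18 | (1E,3S)-1-[(2R,3S,4R)-3-{(2S)-2-{[tert-butyl(dimethyl)silyl]oxy}-3-methylbut-3-en-1-yl}-4-methyl-5-oxooxolan-2-yl]-2-methylhexa-1,5-dien-3-yl (2R)-2-methylbutanoate | CC[C@@H](C)C(=O)O[C@@H](CC=C)/C(C)=C/[C@@H]1OC(=O)[C@H](C)[C@@H]1C[C@H](O[Si](C)(C)C(C)(C)C)C(C)=C | intermediate
19 | (1E,3S)-1-[(2R,3S,4R)-3-[(2S)-2-hydroxy-3-methylbut-3-en-1-yl]-4-methyl-5-oxooxolan-2-yl]-2-methylhexa-1,5-dien-3-yl (2R)-2-methylbutanoate | CC[C@@H](C)C(=O)O[C@@H](CC=C)/C(C)=C/[C@@H]1OC(=O)[C@H](C)[C@@H]1C[C@H](O)C(C)=C | intermediate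
20 | (3R,3aS,5S,6Z,9S,10E,11aR)-5-hydroxy-3,6,10-trimethyl-2-oxo-2,3,3a,4,5,8,9,11a-octahydrocyclodeca[b]furan-9-yl (2R)-2-methylbutanoate | CC[C@@H](C)C(=O)O[C@H]1C/C=C(/C)[C@@H](O)C[C@@H]2[C@H](/C=C/1C)OC(=O)[C@@H]2C | target

**Step count**
Total: 13 steps. Longest linear sequence: 8 steps (steps 6, 7, 8, 9, 10, 11, 12, 13; the branch through steps 1, 3, 4, 5 is equally long).

**The three steps most likely to fail**

Step 10 (the proposed new coupling). The acid may be too weak to activate the ester-deactivated boronate, or it may fail to override the two chiral partners. The fallback uses known metal-mediated Barbier chemistry without catalyst control. It sets out from 13: NBS/Me2S (CH2Cl2, 0 °C) converts the alcohol with allylic transposition into methyl (2Z,5S)-2-(bromomethyl)-5-{[tert-butyl(dimethyl)silyl]oxy}-6-methylhepta-2,6-dienoate F1. Indium powder in THF/aqueous NH4Cl then couples F1 with 8 through a closed transition state that gives only syn adducts, and these lactonise in the flask with a trace of p-TsOH. The result is a mixture of 17 and its cis-lactone diastereomer (1E,3S)-1-[(2R,3R)-3-{(2S)-2-{[tert-butyl(dimethyl)silyl]oxy}-3-methylbut-3-en-1-yl}-4-methylidene-5-oxooxolan-2-yl]-2-methylhexa-1,5-dien-3-yl (2R)-2-methylbutanoate F2, which is removed by chromatography. The route is rejoined at 17.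

Step 13 (ring-closing metathesis). The hindered 1,1-disubstituted allylic-alcohol olefin may not engage, dimerisation may win, or some E isomer may form. The fallback closes the ring onto an enone and sets C9 afterwards. It sets out from 19: Dess–Martin periodinane (NaHCO3, CH2Cl2) gives the isopropenyl ketone (1E,3S)-2-methyl-1-[(2R,3S,4R)-4-methyl-3-(3-methyl-2-oxobut-3-en-1-yl)-5-oxooxolan-2-yl]hexa-1,5-dien-3-yl (2R)-2-methylbutanoate F3. Ring-closing metathesis of this electron-poor enone (same catalyst, PhMe, high dilution, 80 °C) gives the macrocyclic enone (3R,3aS,6Z,9S,10E,11aR)-3,6,10-trimethyl-2,5-dioxo-2,3,3a,4,5,8,9,11a-octahydrocyclodeca[b]furan-9-yl (2R)-2-methylbutanoate F4; there is no allylic alcohol to isomerise and the enone does not homodimerise. Reagent-controlled 1,2-reduction with (R)-Me-CBS and catecholborane (PhMe, −78 °C) then gives 20 directly, where the route is rejoined.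

Step 6 (organocatalytic aldol on methacrolein). This small, polymerisable enal is an untested acceptor, so ee or yield may be poor. The fallback is the known Lewis-base-catalysed Mukaiyama acetate aldol followed by reduction. It sets out from 9: SiCl4 with a chiral bisphosphoramide catalyst and the tert-butyldimethylsilyl ketene acetal of methyl acetate (CH2Cl2, −78 °C) gives methyl (3S)-3-hydroxy-4-methylpent-4-enoate F5. TBSOTf/2,6-lutidine gives methyl (3S)-3-{[tert-butyl(dimethyl)silyl]oxy}-4-methylpent-4-enoate F6, and iBu2AlH (CH2Cl2, −78 °C) reduces the ester to 11, where the route is rejoined.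

**Further compounds**
F1 | step 10 | methyl (2Z,5S)-2-(bromomethyl)-5-{[tert-butyl(dimethyl)silyl]oxy}-6-methylhepta-2,6-dienoate | COC(=O)/C(CBr)=C/C[C@H](O[Si](C)(C)C(C)(C)C)C(C)=C
F2 | step 10 | (1E,3S)-1-[(2R,3R)-3-{(2S)-2-{[tert-butyl(dimethyl)silyl]oxy}-3-methylbut-3-en-1-yl}-4-methylidene-5-oxooxolan-2-yl]-2-methylhexa-1,5-dien-3-yl (2R)-2-methylbutanoate | CC[C@@H](C)C(=O)O[C@@H](CC=C)/C(C)=C/[C@H]1OC(=O)C(=C)[C@H]1C[C@H](O[Si](C)(C)C(C)(C)C)C(C)=C
F3 | step 13 | (1E,3S)-2-methyl-1-[(2R,3S,4R)-4-methyl-3-(3-methyl-2-oxobut-3-en-1-yl)-5-oxooxolan-2-yl]hexa-1,5-dien-3-yl (2R)-2-methylbutanoate | CC[C@@H](C)C(=O)O[C@@H](CC=C)/C(C)=C/[C@@H]1OC(=O)[C@H](C)[C@@H]1CC(=O)C(C)=C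
F4 | step 13 | (3R,3aS,6Z,9S,10E,11aR)-3,6,10-trimethyl-2,5-dioxo-2,3,3a,4,5,8,9,11a-octahydrocyclodeca[b]furan-9-yl (2R)-2-methylbutanoate | CC[C@@H](C)C(=O)O[C@H]1C/C=C(/C)C(=O)C[C@@H]2[C@H](/C=C/1C)OC(=O)[C@@H]2C
F5 | step 6 | methyl (3S)-3-hydroxy-4-methylpent-4-enoate | COC(=O)C[C@H](O)C(C)=C
F6 | step 6 | methyl (3S)-3-{[tert-butyl(dimethyl)silyl]oxy}-4-methylpent-4-enoate | COC(=O)C[C@H](O[Si](C)(C)C(C)(C)C)C(C)=C
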